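4 questions are asked of the new flask, and we reckon the last two by following one substrate molecule to where it comes to rest.

| setting | autumn | winter | flask |
|---|---|---|---|
| substrate | 0.021 M | 0.033 M | 0.015 M |
| partner | 0.027 M | 0.027 M | 0.0270 M |
| remark | run made earlier | run made earlier |  |
| time |  |  | 2.0 h |

| run | time / min | target / % | isomer of the product A / % | substrate / % |
|---|---|---|---|---|
| autumn | 6.00 | 11.3 | 3.5 | 1.0 |
| autumn | 20.0 | 6.0 | 4.3 | 0.1 |
| autumn | 30.0 | 7.4 | 4.0 | 0.6 |
| autumn | 50.0 | 5.5 | 4.0 | 0.4 |
| autumn | 80.0 | 5.8 | 4.4 | 0 |
| autumn | 90.0 | 4.5 | 4.6 | 0 |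
| autumn | 120 | 5.7 | 3.9 | 0 |
| winter | 10.0 | 4.6 | 2.5 | 10.0 |
| winter | 15.0 | 4.9 | 3.2 | 9.2 |
| winter | 20.0 | 4.6 | 3.6 | 9.9 |
| winter | 30.0 | 5.0 | 3.1 | 9.6 |
| winter | 50.0 | 4.2 | 3.1 | 9.6 |
| winter | 80.0 | 5.1 | 2.5 | 10.5 |
| winter | 120 | 4.9 | 3.9 | 9.1 |

(each reading ± 0.5 percentage points)

1. share of target in target plus isomer of the product A at 0.80 s
2. share of target in target plus isomer of the product A at 1.0 min
3. share of target in target plus isomer of the product A at 2.0 h
4. which of target and isomer of the product A there is more of at 2.0 h



In the autumn run the readings from 50.0 min on are flat within scatter, and substrate reads 0% at the last reading, so we average them. In the autumn run, target averages 5.37% of the substrate charged over those readings. We call this the resting yield: the fraction of consumed substrate that stands as target once the readings are flat. Over the same autumn readings, isomer of the product A averages 4.23%, which makes the share of target 56.0%.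

The new flask charges 1.80 parts of partner per part of substrate, so substrate is the limiting reagent, as in autumn, and we carry the resting yield over unchanged.

The weak link is the autumn share, which rests on 4 scattered readings of each product. We reforge it with the winter run, whose readings are flat within scatter and give a share of 60.3%. Midway between the two runs, we commit to 58.2% at 2.0 h, with target ahead. We put no number of our own on the earlier times.

The forecast gave 80% at 0.80 s, 76% at 1.0 min and 20% at 2.0 h, with isomer of the product A ahead, judging that “target seems to be destroyed by surplus partner until that partner is spent”.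

The flask gives 99.8%, 95.3% and 57.0% at those times, with target ahead, 5.63% against 4.25%.

    substrate ⇌ other conformer (K = 0.0740, k = 0.00800 s⁻¹)
    substrate + partner → target (k = 1.60 L mol⁻¹ s⁻¹)
    partner + other conformer → isomer of the product A (k = 1.30 L mol⁻¹ s⁻¹)
    other conformer ⇌ dormant form (K = 11.0, k = 0.0370 s⁻¹)
    target ⇌ isomer of the product B (K = 16.0, k = 0.00850 s⁻¹)

In the flask, target stands at 5.63% at 1.00 h and 5.63% at 20.0 h, beside the 5.37% we carried, with 44% of the partner still unbound at 2.0 h. A neighbour flask charges 0.060 M of substrate with the partner unchanged, so partner is 45.0% of the substrate charge and is first to run out, 0% left at 2.00 h. Counting one part of substrate taken up per part of partner, the resting yield gives target at 2.42% of the charge, and that flask holds 2.57%.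

The readings were computed from invented constants; noise was put on by code.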